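## Structural features

The target is the mixed diester of (3R,3'R,6'R)-lutein: a C40 chain of nine conjugated all-E double bonds (C7 to C7', methyl branches on C9, C13, C13' and C9') that ends in a β ring (cyclohexene with the tetrasubstituted C5=C6 bond in conjugation, tetradecanoate on C3) and in an ε ring (cyclohexene with an isolated C4'=C5' bond, chain on the sp3 carbon C6', hexadecanoate on C3'). Of the three stereocentres, C3 stands alone in the β ring, whereas C3' and C6' share the ε ring in a 1,4 relationship across C4'=C5' and must be trans, so C3' is far from C3 but not from C6'. Fragile are the polyene (oxygen, light, acid), the allylic C3'–O bond (ionisation with elimination or epimerisation), the doubly allylic C6'–H bond (its shift would draw C4'=C5' into conjugation and erase the stereocentre) and both esters (alkoxide). The carbon skeleton is the easy part, since it falls into the classical C15 + C10 + C15 pieces. The real difficulty is double: two oxygen atoms of defined configuration on sp3 carbons at opposite ends of an otherwise unfunctionalised hydrocarbon, and two secondary hydroxyls of similar hindrance that must carry two different fatty acyl groups. The key step exploits that oxygen occurs only on C3 (unactivated methylene of the β ring) and on C3' (allylic methylene of the ε ring): the hydrocarbon 13 already holds the whole skeleton and C6', and its two end rings differ in constitution, so one ring-specific haem enzyme per ring can make each C–O bond at the very end. In the ε ring that enzyme has to override not only C2' but also the intrinsically weakest, doubly allylic C6'–H bond and the C5' end of the allylic radical.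

## Logic of the disconnections

**17 ⇒ 16.** The acyl C–O bond of the hexadecanoate on O3' is cut. The allylic ester is the function most prone to ionisation and elimination, so it goes on last, onto a substrate with a single free hydroxyl. One acyl chain is removed and no selectivity question remains in the forward direction. The forward acylation must stay buffered and basic, so that only the O–H bond and never the C3'–O bond is broken.

**16 ⇒ 15.** The acyl C–O bond of the tetradecanoate on O3 is cut. This exposes the diol 15, which is the product of the key step and carries no acyl chain at all. The forward step must tell the C3 hydroxyl (saturated ring position between two methylene groups) from the allylic C3' hydroxyl. A lipase with an irreversible acyl donor is the tool, and it must stop after one acylation.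

**15 ⇒ 13 (by way of 14).** The C3–O and C3'–O bonds are cut and replaced by C–H. These are the only heteroatom bonds on the skeleton; removing them deletes two of the three stereocentres and all polar functionality, so everything before is protecting-group-free hydrocarbon chemistry. The forward step must oxidise one unactivated CH2 next to an allylic CH2 in one ring and one allylic CH2 next to a doubly allylic CH in the other, each on one face, with eleven C=C bonds as bystanders. Only ring-specific haem monooxygenases can do this, and they require 13 to be all-E, enantiopure at C6', and presented in a form they can take up.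

**13 ⇒ 7 + 10.** The C11=C12 double bond is cut. It is a disubstituted olefin between a formyl carbon and a phosphorus-bearing carbon, the natural Wittig site, and the cut splits off the achiral β-ring C15 unit. The gain is a C25 aldehyde plus a C15 salt. The forward step needs E geometry (or later equilibration) and a base that leaves the C6'–H bond alone.

**7 ⇒ 3 + 4.** The C11'=C12' double bond is cut by the same logic, which makes the symmetric dialdehyde 4 the central C10 unit. All remaining pieces are C15 or smaller. The forward step must let only one of the two equivalent formyl groups of 4 react.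

**3 ⇒ 2 ⇒ 1 and 10 ⇒ 9 ⇒ 8.** First the C11–P bond is cut with allylic transposition (the leaving oxygen sits on C9 in 2 and 9), then the C9–C10 bond made by vinyl addition to the ketone. This reaches the C13 ketones 1 and 8, of which 1 supplies C6' in the correct configuration. The cationic phosphonium-forming step must not trigger loss of the C6' proton, and carbonyl addition must outrun enolisation.

## Other disconnections considered

**Alternative 1:** The cut is made inside the (3'R,6'R)-3'-palmitoyloxy ε C15 silyl ether A2. The C6'–H and C4'–H bonds are removed and the double bond is pushed back from C4'=C5' to C5'=C6', which leads to the C4' tosylhydrazone A1 of the 3'-palmitoyloxy-4'-oxo β-type C15 silyl ether.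
- Forward key step: a dialkoxyborane would reduce the C=N bond of A1 (new C4'–H) and buffered base would expel sulfinate. The allylic diazene would then lose nitrogen in a concerted retro-ene (1,5-hydrogen) shift that places hydrogen on C6' from the face on which nitrogen sat at C4' and leaves the C4'=C5' bond, giving A2.
- In its favour: the contra-thermodynamic, deconjugated ε double bond is made under non-equilibrating conditions. C6' is created by 1,4 transfer of chirality from C3' (hydride anti to the acyloxy group, hydrogen then delivered syn to it, chain trans to oxygen). The palmitate is already in place on its own half, so the two hydroxyls never have to be told apart.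
- Where it is equal or better: on the last point it is better than the chosen plan. In needing no enzyme and no special substrate delivery it is at least its equal in practicality.
- Against it here: an α-acyloxy tosylhydrazone can lose carboxylate to an azoalkene or epimerise at C3' under the basic elimination conditions. Hydrazone formation at the hindered conjugated C4' ketone would be slow. Every leak in the facial selectivity of the C=N reduction would appear as the C6' epimer, which cannot be repaired later. The palmitate would have to survive hydride and the basic olefinations that follow.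
- Comparison: structurally it builds C6' by relay from C3', whereas the chosen plan buys C6' with 1 and lets an enzyme place C3' against it. Mechanistically it is a stoichiometric, substrate-controlled pericyclic sequence against catalyst-controlled C–H oxidation. In step economy it would deliver only one C15 unit after an estimated seven or more steps; the β half with its (3R) myristate, the C10 unit 4 and two olefinations would still be needed, against nine steps in all for the chosen plan.

**Alternative 2:** The cut is the C6–C7 single bond between the β ring and the polyene of (3R)-3-myristoyloxyretinol A5. It gives the tetrasubstituted cyclohexenyl triflate A3 and the all-E tetraenyl stannane A4.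
- Forward key step: zerovalent palladium carrying a weakly bound triarylarsine would insert into the C–O bond of A3, A4 would transmetalate, and reductive elimination would form C6–C7 (Stille coupling) with retention of olefin geometry.
- In its favour: the C3 stereocentre would come from a chiral-pool hydroxy ketone long before any polyene exists, and the myristate is attached at that stage. Neither the configuration at C3 nor the regiochemistry of acylation then depends on a late selective step.
- Where it is equal or better: on both of those points it is better than the chosen plan. The coupling also joins ring and chain without a new E/Z question, where the chosen Wittig steps need thermal equilibration.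
- Against it here: A3 is flanked by a methyl group and a gem-dimethyl carbon, so oxidative addition and transmetalation would be slow; forcing conditions invite protodestannylation, homocoupling and E/Z scrambling of A4. Stoichiometric tin residues are hard to remove from a lipophilic polyene ester. The step solves only the easier half: the ε half with C3' and C6' needs a separate answer, and the two C20 halves must still be joined at C15=C15' in the presence of both esters.
- Comparison: structurally it addresses the ring with one isolated stereocentre and leaves the difficult ε ring untouched. Mechanistically it is a well-understood cross-coupling at its steric limit, against an enzymatic oxidation that is selective but limited by substrate uptake. In step economy a route through A5 would need clearly more than nine steps (an estimated fifteen or more).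

**Alternative 3:** The cut is the C3'–H bond of the ring carbinol in (3R,6R)-3-hydroxy-α-ionone A7, which leads back to racemic 3-oxo-α-ionone A6.
- Forward key step: a ketoreductase with a recycled nicotinamide cofactor would reduce only the (6R) enantiomer of A6 at the ring carbonyl from one face. A mild base would racemise the unreacted enantiomer through the extended dienolate (the C6 hydrogen is γ to the ring enone), so that in a dynamic kinetic resolution all material would end as trans-configured A7.
- In its favour: both stereocentres of the ε ring would be fixed in one catalytic step from a cheap racemate. A7 is an established ε building block that could carry its palmitate before the halves are joined, again avoiding the late differentiation of two hydroxyls.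
- Where it is equal or better: the substrate is a small polar ketone that reductases accept at high loading, so this enzymatic step is more practical than hydroxylation of the C40 hydrocarbon 13. On that point, and on the acylation regiochemistry, the alternative is better.
- Against it here: the dienolate that racemises C6 can also be reprotonated at C4, which moves the ring double bond out of conjugation with the ring ketone and into conjugation with the side chain, draining substrate. The enzyme must also distinguish the ring ketone from the side-chain ketone. Only the ε half is solved: a (3R)-configured β unit from the chiral pool, hydroxyl protection or early acylation, and the C15 + C10 + C15 assembly with oxygenated units are still required.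
- Comparison: structurally it sets C3' and C6' together and early, where the chosen plan buys C6' and sets C3' last. Mechanistically both rely on an enzyme for the decisive selectivity; carbonyl reduction is the more robust transformation and C–H hydroxylation the more direct one. In step economy it would need an estimated thirteen to fifteen steps against nine, because the chosen plan makes both C–O bonds and both new stereocentres in one step and needs no oxygenated chiral building block.

Key step: step 7

Assumption: (R)-α-ionone (1) is bought in high enantiomeric purity, and the two recombinant hydroxylases of step 7 with their redox partners are prepared by protein expression and are treated as catalysts, not as steps of the route.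

## Route

Step 1
Reactants: 1 (R)-α-ionone, (3E)-4-[(1R)-2,6,6-trimethylcyclohex-2-en-1-yl]but-3-en-2-one
Product: 2 (6R)-vinyl-α-ionol, (1E)-3-methyl-1-[(1R)-2,6,6-trimethylcyclohex-2-en-1-yl]penta-1,4-dien-3-ol (both C3 epimers)
Conditions: CH2=CHMgBr (1.2 equiv), THF, −20 → 0 °C; sat. aq. NH4Cl
Reagents that add atoms: vinylmagnesium bromide, C=C[Mg]Br
Why: Grignard 1,2-addition to the enone carbonyl; the organomagnesium reagent at low temperature should add faster than it enolises, so the γ-hydrogen on C6 (the stereocentre) is left alone. The new carbinol carbon forms as both epimers, which is irrelevant because it becomes sp2 in step 2.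

Step 2
Reactants: 2 (6R)-vinyl-α-ionol
Product: 3 (6R)-α-C15 phosphonium bromide, [(2E,4E)-3-methyl-5-[(1R)-2,6,6-trimethylcyclohex-2-en-1-yl]penta-2,4-dien-1-yl]triphenylphosphonium bromide
Conditions: PPh3·HBr (1.05 equiv), MeOH, 0 °C → rt, dark; crystallise (EtOAc)
Reagents that add atoms: triphenylphosphine hydrobromide, Br.c1ccc(cc1)P(c1ccccc1)c1ccccc1
Why: SN1' substitution: one equivalent of acid ionises the tertiary bis-allylic alcohol and the phosphine captures the delocalised cation at its unhindered primary terminus, the standard route to C15 phosphonium salts in retinoid chemistry. The trisubstituted C9=C10 bond should form mainly E, the salt is purified by crystallisation, and C6 takes no part.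

Step 3
Reactants: 3 (6R)-α-C15 phosphonium bromide; 4 (2E,4E,6E)-2,7-dimethylocta-2,4,6-trienedial (C10 dialdehyde)
Product: 7 ε-end C25 aldehyde (2E,4E,6E,8E,10E,12E)-2,7,11-trimethyl-13-[(1R)-2,6,6-trimethylcyclohex-2-en-1-yl]trideca-2,4,6,8,10,12-hexaenal, via α-C15 ylide 5 (not isolated), via 11'Z aldehyde 6 (not isolated)
Conditions: 4 (2.5 equiv), NaOMe (1.05 equiv, slow addition), CH2Cl2/MeOH, −10 → 20 °C; then heptane, 90 °C, Ar, dark; SiO2 (4 recovered)
Reagents that add atoms: none
Why: Wittig olefination of a semi-stabilised allylic ylide with one formyl group of the dialdehyde; the excess of 4 and the lower electrophilicity of the remaining formyl group once it is conjugated with a hexaene should hold the reaction at mono-olefination. The new C11'=C12' bond forms as an E/Z mixture, and the sterically hindered 11'Z isomer should relax thermally to the all-E aldehyde.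

Step 4
Reactants: 8 β-ionone, (3E)-4-(2,6,6-trimethylcyclohex-1-en-1-yl)but-3-en-2-one
Product: 9 vinyl-β-ionol, (1E)-3-methyl-1-(2,6,6-trimethylcyclohex-1-en-1-yl)penta-1,4-dien-3-ol (racemic)
Conditions: CH2=CHMgBr (1.2 equiv), THF, −10 → 0 °C; sat. aq. NH4Cl
Reagents that add atoms: vinylmagnesium bromide, C=C[Mg]Br
Why: Grignard 1,2-addition to the dienone carbonyl as in step 1; the racemic carbinol centre disappears in step 5.

Step 5
Reactants: 9 vinyl-β-ionol
Product: 10 β-C15 phosphonium bromide, [(2E,4E)-3-methyl-5-(2,6,6-trimethylcyclohex-1-en-1-yl)penta-2,4-dien-1-yl]triphenylphosphonium bromide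
Conditions: PPh3·HBr (1.05 equiv), MeOH, rt, dark; crystallise (EtOAc)
Reagents that add atoms: triphenylphosphine hydrobromide, Br.c1ccc(cc1)P(c1ccccc1)c1ccccc1
Why: SN1' capture of the trienyl cation by the phosphine at the primary terminus, the same reaction as step 2 on the achiral β series; crystallisation should remove the minor 9Z salt.

Step 6
Reactants: 7 ε-end C25 aldehyde; 10 β-C15 phosphonium bromide
Product: 13 (6'R)-α-carotene [(6'R)-β,ε-carotene; all-E], via β-C15 ylide 11 (not isolated), via 11Z carotene 12 (not isolated)
Conditions: 10 (1.3 equiv), NaOMe (1.35 equiv), CH2Cl2/MeOH, 0 °C → rt; then heptane, reflux, Ar, dark; crystallise (CH2Cl2/MeOH)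
Reagents that add atoms: none
Why: Second Wittig olefination, now at the single formyl group of 7, forms C11=C12; the hindered 11Z isomer should equilibrate thermally and the all-E hydrocarbon should crystallise, which also removes the phosphine oxide. Methoxide cannot deprotonate the C6'–H bond and no acid is present, so the stereocentre is carried through unchanged.

Step 7
Reactants: 13 (6'R)-α-carotene
Product: 15 (3R,3'R,6'R)-lutein [(3R,3'R,6'R)-β,ε-carotene-3,3'-diol], via zeinoxanthin 14 (not isolated)
Conditions: CYP97A3 + CYP97C1 (recombinant, E. coli membrane fraction), ferredoxin, ferredoxin–NADP+ reductase, NADP+ (cat.), D-glucose, glucose dehydrogenase, air, 13 in Tween 80/phosphatidylcholine micelles, phosphate buffer pH 7.5, 28 °C, dark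
Reagents that add atoms: dioxygen, O=O
Why: Each haem enzyme runs the usual P450 cycle: the substrate displaces water from the trivalent iron, two electrons from NADPH arrive through the reductase and ferredoxin, O2 binds, and cleavage of its O–O bond leaves the oxo-iron (tetravalent iron) porphyrin radical cation. This oxidant abstracts a hydrogen atom from C3 of the β ring (CYP97A3) or from C3' of the ε ring (CYP97C1), and the carbon radical should collapse onto the iron-bound hydroxyl faster than it can invert or, at C3', rebound at C5', so oxygen takes the place of the hydrogen with retention. The closest known reaction type is this same biosynthetic ring hydroxylation of α-carotene by the paired CYP97 hydroxylases in recombinant hosts; the β ring is expected to react first to give 14, which the ε-ring enzyme then completes. No ring is closed and no skeletal bond is made. C3 (R) is controlled by the active site of the β-ring enzyme, which presents one of the two C3 hydrogens to the oxo-iron; C3' (R), trans to the chain on C6', is controlled by the ε-ring enzyme, which recognises the natural (6'R) ring. The step needs site selectivity for C3 over the weaker allylic C4–H bond and for C3' over the doubly allylic C6'–H bond and C2', and chemoselectivity against epoxidation of eleven C=C bonds; none of this is inherent in 13. What the substrate contributes is two constitutionally different end rings, each fitting only its own enzyme, and a rigid all-E polyene that lets only the end ring reach the haem.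

Step 8
Reactants: 15 (3R,3'R,6'R)-lutein
Product: 16 lutein 3-O-myristate, (3R,3'R,6'R)-3'-hydroxy-β,ε-caroten-3-yl tetradecanoate
Conditions: immobilised lipase (Burkholderia cepacia lipase or Candida antarctica lipase B, chosen by screening), vinyl myristate (3 equiv), toluene, 40 °C, Ar, dark; stopped at the mono-ester
Reagents that add atoms: vinyl myristate (vinyl tetradecanoate), C=COC(=O)CCCCCCCCCCCCC
Why: Lipase-catalysed irreversible transesterification through a serine acyl-enzyme; the vinyl alcohol set free tautomerises, so the acylation cannot run backwards. The C3 hydroxyl sits between two methylene groups on the saturated side of the β ring, whereas the C3' hydroxyl is allylic and flanked by an sp2 carbon in the ring that also carries the chain; the lipase is screened for the ability to read this difference, and no stereocentre is touched.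

Step 9
Reactants: 16 lutein 3-O-myristate
Product: 17 lutein 3-O-myristate 3'-O-palmitate (target), (3R,3'R,6'R)-3-(tetradecanoyloxy)-β,ε-caroten-3'-yl hexadecanoate
Conditions: palmitoyl chloride (1.5 equiv), pyridine (5 equiv), DMAP (0.1 equiv), CH2Cl2, 0 °C → rt, Ar, dark
Reagents that add atoms: palmitoyl chloride (hexadecanoyl chloride), CCCCCCCCCCCCCCCC(=O)Cl
Why: DMAP-catalysed acylation (acyl transfer through the N-acylpyridinium ion) of the only remaining hydroxyl. Excess pyridine keeps the medium basic, so the O–H bond and not the allylic C3'–O bond is broken and C3' keeps its configuration.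

## Compound list

1 | (R)-α-ionone, (3E)-4-[(1R)-2,6,6-trimethylcyclohex-2-en-1-yl]but-3-en-2-one | C1C=C(C)[C@H](/C=C/C(C)=O)C(C)(C)C1 | starting material
2 | (6R)-vinyl-α-ionol, (1E)-3-methyl-1-[(1R)-2,6,6-trimethylcyclohex-2-en-1-yl]penta-1,4-dien-3-ol (both C3 epimers) | C1C=C(C)[C@H](/C=C/C(C)(O)C=C)C(C)(C)C1 | intermediate
3 | (6R)-α-C15 phosphonium bromide, [(2E,4E)-3-methyl-5-[(1R)-2,6,6-trimethylcyclohex-2-en-1-yl]penta-2,4-dien-1-yl]triphenylphosphonium bromide | C1C=C(C)[C@H](/C=C/C(C)=C/C[P+](c2ccccc2)(c2ccccc2)c2ccccc2)C(C)(C)C1.[Br-] | intermediate
4 | (2E,4E,6E)-2,7-dimethylocta-2,4,6-trienedial (C10 dialdehyde) | O=C/C(C)=C/C=C/C=C(C)/C=O | starting material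
5 | α-C15 ylide, [(2E,4E)-3-methyl-5-[(1R)-2,6,6-trimethylcyclohex-2-en-1-yl]penta-2,4-dien-1-ylidene]triphenylphosphorane | C1C=C(C)[C@H](/C=C/C(C)=C/C=P(c2ccccc2)(c2ccccc2)c2ccccc2)C(C)(C)C1 | intermediate (not isolated)
6 | 11'Z aldehyde, (2E,4E,6E,8Z,10E,12E)-2,7,11-trimethyl-13-[(1R)-2,6,6-trimethylcyclohex-2-en-1-yl]trideca-2,4,6,8,10,12-hexaenal | C1C=C(C)[C@H](\C=C\C(C)=C\C=C/C(C)=C/C=C/C=C(C)/C=O)C(C)(C)C1 | intermediate (not isolated)
7 | ε-end C25 aldehyde, (2E,4E,6E,8E,10E,12E)-2,7,11-trimethyl-13-[(1R)-2,6,6-trimethylcyclohex-2-en-1-yl]trideca-2,4,6,8,10,12-hexaenal | C1C=C(C)[C@H](/C=C/C(C)=C/C=C/C(C)=C/C=C/C=C(C)/C=O)C(C)(C)C1 | intermediate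
8 | β-ionone, (3E)-4-(2,6,6-trimethylcyclohex-1-en-1-yl)but-3-en-2-one | CC(=O)/C=C/C1=C(C)CCCC1(C)C | starting material
9 | vinyl-β-ionol, (1E)-3-methyl-1-(2,6,6-trimethylcyclohex-1-en-1-yl)penta-1,4-dien-3-ol (racemic) | C=CC(C)(O)/C=C/C1=C(C)CCCC1(C)C | intermediate
10 | β-C15 phosphonium bromide, [(2E,4E)-3-methyl-5-(2,6,6-trimethylcyclohex-1-en-1-yl)penta-2,4-dien-1-yl]triphenylphosphonium bromide | [Br-].c1ccccc1[P+](c1ccccc1)(c1ccccc1)C/C=C(C)/C=C/C1=C(C)CCCC1(C)C | intermediate
11 | β-C15 ylide, [(2E,4E)-3-methyl-5-(2,6,6-trimethylcyclohex-1-en-1-yl)penta-2,4-dien-1-ylidene]triphenylphosphorane | c1ccccc1P(c1ccccc1)(c1ccccc1)=C/C=C(C)/C=C/C1=C(C)CCCC1(C)C | intermediate (not isolated)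
12 | 11Z carotene, (6'R,11Z)-β,ε-carotene | C1C=C(C)[C@H](/C=C/C(C)=C/C=C/C(C)=C/C=C/C=C(C)/C=C\C=C(C)\C=C\C2=C(C)CCCC2(C)C)C(C)(C)C1 | intermediate (not isolated)
13 | (6'R)-α-carotene, (6'R)-β,ε-carotene, all-E | C1C=C(C)[C@H](/C=C/C(C)=C/C=C/C(C)=C/C=C/C=C(C)/C=C/C=C(C)/C=C/C2=C(C)CCCC2(C)C)C(C)(C)C1 | intermediate
14 | zeinoxanthin, (3R,6'R)-β,ε-caroten-3-ol | C1C=C(C)[C@H](/C=C/C(C)=C/C=C/C(C)=C/C=C/C=C(C)/C=C/C=C(C)/C=C/C2=C(C)C[C@@H](O)CC2(C)C)C(C)(C)C1 | intermediate (not isolated)
15 | (3R,3'R,6'R)-lutein, (3R,3'R,6'R)-β,ε-carotene-3,3'-diol | O[C@H]1C=C(C)[C@H](/C=C/C(C)=C/C=C/C(C)=C/C=C/C=C(C)/C=C/C=C(C)/C=C/C2=C(C)C[C@@H](O)CC2(C)C)C(C)(C)C1 | intermediate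
16 | lutein 3-O-myristate, (3R,3'R,6'R)-3'-hydroxy-β,ε-caroten-3-yl tetradecanoate | O[C@H]1C=C(C)[C@H](/C=C/C(C)=C/C=C/C(C)=C/C=C/C=C(C)/C=C/C=C(C)/C=C/C2=C(C)C[C@@H](OC(=O)CCCCCCCCCCCCC)CC2(C)C)C(C)(C)C1 | intermediate
17 | lutein 3-O-myristate 3'-O-palmitate, (3R,3'R,6'R)-3-(tetradecanoyloxy)-β,ε-caroten-3'-yl hexadecanoate | CCCCCCCCCCCCCCCC(=O)O[C@H]1C=C(C)[C@H](/C=C/C(C)=C/C=C/C(C)=C/C=C/C=C(C)/C=C/C=C(C)/C=C/C2=C(C)C[C@@H](OC(=O)CCCCCCCCCCCCC)CC2(C)C)C(C)(C)C1 | target

## Step count and least certain steps

Total step count: 9. Longest linear sequence: 7 steps (1, 2, 3, 6, 7, 8, 9); steps 4 and 5 form the short branch.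

**Step 7 (key step).** The most likely failure is insufficient transfer of the crystalline, water-insoluble hydrocarbon to the membrane-associated enzymes, so that conversion stays low. Stalling after the first hydroxylation and uncoupled turnover, which releases reduced oxygen species that bleach the polyene, are further risks. Fallback: the late C–H oxidation is abandoned and both oxygens are carried in on the C15 units by known Wittig chemistry; it sets out from 4 and comes back to the route at 15. (3R,6R)-3-Hydroxy-α-ionone A7 (from the reductase approach of alternative 3, or by lipase resolution of the racemic trans alcohol) would be taken through the operations of steps 1 and 2 (CH2=CHMgBr in excess, then PPh3·HBr) by way of (3R,6R)-3-hydroxy-vinyl-α-ionol F1 to the (3R,6R)-3-hydroxy-α-C15 phosphonium bromide F2. Wittig reaction of F2 with excess 4 as in step 3 would give the (3'R,6'R)-3'-hydroxy ε C25 aldehyde F3. (3R)-3-Hydroxy-β-ionone F4, a known building block derived from the commercial chiral-pool ketone (4R,6R)-4-hydroxy-2,2,6-trimethylcyclohexanone, would be converted by the same two operations through (3R)-3-hydroxy-vinyl-β-ionol F5 into the (3R)-3-hydroxy-β-C15 phosphonium bromide F6. Wittig reaction of F6 with F3 under the conditions of step 6 would give 15 with free hydroxyls throughout. The price is a longer route and the loss of the single-step installation of both oxygens.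

**Step 8.** The most likely failure is insufficient discrimination between the C3 and C3' hydroxyls by the lipase, so that both monoesters and the diester form together; slow turnover because the C40 diol fits the acyl-enzyme poorly is the second risk. The screen is run with both vinyl esters, since an enzyme selective for C3' serves equally well: vinyl palmitate would then give lutein 3'-O-palmitate F7, and myristoyl chloride under the conditions of step 9 would complete 17. Fallback: the allylic position is singled out chemically instead of enzymatically; it sets out from 15 and comes back at 16. Activated MnO2 in CH2Cl2 oxidises only the allylic alcohol and would give 3'-oxolutein F8. Myristoyl chloride, pyridine and DMAP would acylate the remaining C3 hydroxyl to 3'-oxolutein 3-O-myristate F9. Luche reduction (NaBH4, CeCl3·7H2O, MeOH/THF, −40 °C) reduces the enone carbonyl in the presence of the ester and should give 16 together with its C3' epimer, 3'-epilutein 3-O-myristate F10, which would be separated by chromatography and returned to F9 with MnO2. The weak point of this fallback is the modest facial control expected in the hydride addition, which is why it is held in reserve.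

**Step 2.** The most likely failure is loss of the C6 proton from the delocalised cation, or acid-induced migration of the ring double bond, leading to rearranged polyenes and erosion of optical purity at the only stereocentre the hydrocarbon carries. Fallback: no carbocation is formed; it sets out from 1 and comes back at 3. Horner–Wadsworth–Emmons reaction of 1 with the sodium salt of triethyl phosphonoacetate (NaH, THF, 0 °C, phosphonate in slight excess so that no free hydride meets 1) would give ethyl (6R)-α-ionylideneacetate F11, whose 2E isomer is separated from the minor 2Z isomer. Reduction with i-Bu2AlH (toluene, −78 °C) would give (6R)-α-ionylideneethanol F12. Appel bromination (CBr4, PPh3, CH2Cl2, −20 °C) would give the (6R)-α-C15 allylic bromide F13, and PPh3 in toluene at room temperature would convert it into 3.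

**Step 3.** The most likely failure is over-olefination at the second formyl group, which would give the symmetrical C40 hydrocarbon with two ε rings, together with difficult separation of the product from recovered 4; incomplete Z to E equilibration is a lesser risk. Fallback: the symmetric dialdehyde is replaced by a C5 + C20 sequence; it sets out from 3, comes back at 13, and bypasses 4, 7 and 10. Wittig reaction of 3 with commercial (2E)-4-acetoxy-2-methylbut-2-enal (1,2-epoxybutane as acid scavenger, EtOH, reflux) would give (6R)-α-retinyl acetate F14. PPh3·HBr in MeOH would displace the allylic acetate through the polyenyl cation and give (6R)-α-retinyltriphenylphosphonium bromide F15. Wittig reaction of F15 with commercial all-E retinal (NaOMe, CH2Cl2/MeOH), followed by thermal equilibration of the new central C15=C15' bond in heptane, would give 13. The formation of F15 carries the same cation risk as step 2, now with a longer conjugated system.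

## Further compounds

F1 | step 7 | (3R,6R)-3-hydroxy-vinyl-α-ionol, (1R,4R)-4-[(1E)-3-hydroxy-3-methylpenta-1,4-dien-1-yl]-3,5,5-trimethylcyclohex-2-en-1-ol (both carbinol epimers) | O[C@H]1C=C(C)[C@H](/C=C/C(C)(O)C=C)C(C)(C)C1
F2 | step 7 | (3R,6R)-3-hydroxy-α-C15 phosphonium bromide, [(2E,4E)-5-[(1R,4R)-4-hydroxy-2,6,6-trimethylcyclohex-2-en-1-yl]-3-methylpenta-2,4-dien-1-yl]triphenylphosphonium bromide | O[C@H]1C=C(C)[C@H](/C=C/C(C)=C/C[P+](c2ccccc2)(c2ccccc2)c2ccccc2)C(C)(C)C1.[Br-]
F3 | step 7 | (3'R,6'R)-3'-hydroxy ε C25 aldehyde, (2E,4E,6E,8E,10E,12E)-13-[(1R,4R)-4-hydroxy-2,6,6-trimethylcyclohex-2-en-1-yl]-2,7,11-trimethyltrideca-2,4,6,8,10,12-hexaenal | O[C@H]1C=C(C)[C@H](/C=C/C(C)=C/C=C/C(C)=C/C=C/C=C(C)/C=O)C(C)(C)C1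
F4 | step 7 | (3R)-3-hydroxy-β-ionone, (3E)-4-[(4R)-4-hydroxy-2,6,6-trimethylcyclohex-1-en-1-yl]but-3-en-2-one | CC(=O)/C=C/C1=C(C)C[C@@H](O)CC1(C)C
F5 | step 7 | (3R)-3-hydroxy-vinyl-β-ionol, (1E)-1-[(4R)-4-hydroxy-2,6,6-trimethylcyclohex-1-en-1-yl]-3-methylpenta-1,4-dien-3-ol (both carbinol epimers) | C=CC(C)(O)/C=C/C1=C(C)C[C@@H](O)CC1(C)C
F6 | step 7 | (3R)-3-hydroxy-β-C15 phosphonium bromide, [(2E,4E)-5-[(4R)-4-hydroxy-2,6,6-trimethylcyclohex-1-en-1-yl]-3-methylpenta-2,4-dien-1-yl]triphenylphosphonium bromide | [Br-].c1ccccc1[P+](c1ccccc1)(c1ccccc1)C/C=C(C)/C=C/C1=C(C)C[C@@H](O)CC1(C)C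
F7 | step 8 | lutein 3'-O-palmitate, (3R,3'R,6'R)-3-hydroxy-β,ε-caroten-3'-yl hexadecanoate | CCCCCCCCCCCCCCCC(=O)O[C@H]1C=C(C)[C@H](/C=C/C(C)=C/C=C/C(C)=C/C=C/C=C(C)/C=C/C=C(C)/C=C/C2=C(C)C[C@@H](O)CC2(C)C)C(C)(C)C1
F8 | step 8 | 3'-oxolutein, (3R,6'R)-3-hydroxy-β,ε-caroten-3'-one | O=C1C=C(C)[C@H](/C=C/C(C)=C/C=C/C(C)=C/C=C/C=C(C)/C=C/C=C(C)/C=C/C2=C(C)C[C@@H](O)CC2(C)C)C(C)(C)C1
F9 | step 8 | 3'-oxolutein 3-O-myristate, (3R,6'R)-3'-oxo-β,ε-caroten-3-yl tetradecanoate | O=C1C=C(C)[C@H](/C=C/C(C)=C/C=C/C(C)=C/C=C/C=C(C)/C=C/C=C(C)/C=C/C2=C(C)C[C@@H](OC(=O)CCCCCCCCCCCCC)CC2(C)C)C(C)(C)C1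
F10 | step 8 | 3'-epilutein 3-O-myristate, (3R,3'S,6'R)-3'-hydroxy-β,ε-caroten-3-yl tetradecanoate | O[C@@H]1C=C(C)[C@H](/C=C/C(C)=C/C=C/C(C)=C/C=C/C=C(C)/C=C/C=C(C)/C=C/C2=C(C)C[C@@H](OC(=O)CCCCCCCCCCCCC)CC2(C)C)C(C)(C)C1
F11 | step 2 | ethyl (6R)-α-ionylideneacetate, ethyl (2E,4E)-3-methyl-5-[(1R)-2,6,6-trimethylcyclohex-2-en-1-yl]penta-2,4-dienoate | C1C=C(C)[C@H](/C=C/C(C)=C/C(=O)OCC)C(C)(C)C1
F12 | step 2 | (6R)-α-ionylideneethanol, (2E,4E)-3-methyl-5-[(1R)-2,6,6-trimethylcyclohex-2-en-1-yl]penta-2,4-dien-1-ol | C1C=C(C)[C@H](/C=C/C(C)=C/CO)C(C)(C)C1
F13 | step 2 | (6R)-α-C15 allylic bromide, (2E,4E)-1-bromo-3-methyl-5-[(1R)-2,6,6-trimethylcyclohex-2-en-1-yl]penta-2,4-diene | C1C=C(C)[C@H](/C=C/C(C)=C/CBr)C(C)(C)C1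
F14 | step 3 | (6R)-α-retinyl acetate, (2E,4E,6E,8E)-3,7-dimethyl-9-[(1R)-2,6,6-trimethylcyclohex-2-en-1-yl]nona-2,4,6,8-tetraen-1-yl acetate | C1C=C(C)[C@H](/C=C/C(C)=C/C=C/C(C)=C/COC(C)=O)C(C)(C)C1
F15 | step 3 | (6R)-α-retinyltriphenylphosphonium bromide, [(2E,4E,6E,8E)-3,7-dimethyl-9-[(1R)-2,6,6-trimethylcyclohex-2-en-1-yl]nona-2,4,6,8-tetraen-1-yl]triphenylphosphonium bromide | C1C=C(C)[C@H](/C=C/C(C)=C/C=C/C(C)=C/C[P+](c2ccccc2)(c2ccccc2)c2ccccc2)C(C)(C)C1.[Br-]
A1 | alternative 1 | C4' tosylhydrazone of the (3'R)-3'-palmitoyloxy-4'-oxo β-type C15 tert-butyldimethylsilyl ether | CCCCCCCCCCCCCCCC(=O)O[C@H]1C(=NNS(=O)(=O)c2ccc(C)cc2)C(C)=C(/C=C/C(C)=C/CO[Si](C)(C)C(C)(C)C)C(C)(C)C1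
A2 | alternative 1 | (3'R,6'R)-3'-palmitoyloxy ε C15 tert-butyldimethylsilyl ether | CCCCCCCCCCCCCCCC(=O)O[C@H]1C=C(C)[C@H](/C=C/C(C)=C/CO[Si](C)(C)C(C)(C)C)C(C)(C)C1
A3 | alternative 2 | (4R)-2,6,6-trimethyl-4-(tetradecanoyloxy)cyclohex-1-en-1-yl trifluoromethanesulfonate | FC(F)(F)S(=O)(=O)OC1=C(C)C[C@@H](OC(=O)CCCCCCCCCCCCC)CC1(C)C
A4 | alternative 2 | (2E,4E,6E,8E)-3,7-dimethyl-9-(tributylstannyl)nona-2,4,6,8-tetraen-1-ol | OC/C=C(C)/C=C/C=C(C)/C=C/[Sn](CCCC)(CCCC)CCCC
A5 | alternative 2 | (3R)-3-myristoyloxyretinol (β C20 half) | OC/C=C(C)/C=C/C=C(C)/C=C/C1=C(C)C[C@@H](OC(=O)CCCCCCCCCCCCC)CC1(C)C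
A6 | alternative 3 | racemic 3-oxo-α-ionone, 3,5,5-trimethyl-4-[(1E)-3-oxobut-1-en-1-yl]cyclohex-2-en-1-one | CC(=O)/C=C/C1C(C)=CC(=O)CC1(C)C
A7 | alternative 3 | (3R,6R)-3-hydroxy-α-ionone, (3E)-4-[(1R,4R)-4-hydroxy-2,6,6-trimethylcyclohex-2-en-1-yl]but-3-en-2-one | O[C@H]1C=C(C)[C@H](/C=C/C(C)=O)C(C)(C)C1
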